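The target was what I wanted from this flask, and the isomer of the product was what it turned into, so I began by asking how fast that loss ran.

| setting | Saturday's | Thursday's | flask |
|---|---|---|---|
| substrate | 1.4 M | 2.2 M | 1.0 M |
| remark | run made earlier | run made earlier |  |
| time |  |  | 8.0 h |

| run | time / h | target / % | isomer of the product / % |
|---|---|---|---|
| Saturday's | 0.667 | 64.2 | 34.2 |
| Saturday's | 1.33 | 63.5 | 34.9 |
| Saturday's | 3.00 | 61.1 | 38.5 |
| Saturday's | 8.00 | 52.1 | 47.8 |
| Thursday's | 1.00 | 65.6 | 34.5 |
| Thursday's | 3.00 | 62.7 | 36.8 |
| Thursday's | 5.00 | 60.2 | 38.7 |
| Thursday's | 8.00 | 56.8 | 43.1 |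

(scatter of a reading: 0.5 percentage points)

- ratio of target to isomer of the product at 15 s
- ratio of target to isomer of the product at 8.0 h

- the numbers in the tables scatter by 0.5 percentage points (one standard deviation)
- a reading or a percentage of target counts all its forms, free or not

In percent, the isomer of the product rose differently in the two runs: from 34.2% to 47.8% on Saturday and from 34.5% to 43.1% on Thursday. In concentration, though, c(isomer of the product) gained 0.0260 M h⁻¹ and 0.0270 M h⁻¹. So I took their mean, 0.0265 M h⁻¹, as the drain: the concentration of target turned into isomer each hour, a zero-order loss, which suggested a stock of target keeping a small free amount steady.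

Running each first reading back at the drain gave an isomer share at the start of 33.1%, so a ratio of 2.02 for 15 s. I held that loosely, since no reading comes before 1.00 h on Thursday or 0.667 h on Saturday. Adding the drain over 8.0 h at 1.0 M gave 54.3% isomer and a ratio of 0.841.

The weak link was whether the drain lasts as target falls. Saturday's last stretch gave 0.0260 M h⁻¹, close to the drain, with c(target) down to 0.729 M. The flask had to reach 0.457 M, lower than that reading by 0.273 M, so this was a long extrapolation, and I committed to it as one.

The forecast gave 1.93 and 0.88, holding that “The absolute rate is therefore about 0.025 M/h regardless of concentration”.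

The flask gave 20.4 at 15 s, ten times my figure, and 0.848 at 8.0 h. The stock was crystals, 44.5% of the charge at 8.00 h, counted in target. At the drain those crystals stood for 16.8 h more of loss, and at 80.0 h the flask held 0% crystals.

    substrate ⇌ other conformer (K = 0.410, k = 0.00526 s⁻¹)
    substrate ⇌ target (K = 0.920, k = 0.00228 s⁻¹)
    other conformer → isomer of the product (k = 0.00295 s⁻¹)
    crystals ⇌ target, rate k4*(cs4 - [target]) while solid is left; crystals form when [target] > cs4 (solubility = 10.0 mM, k = 0.0146 s⁻¹)

With 0.40 M of substrate, the drain gives 86.1% isomer and a ratio of 0.161 at 8.0 h. That neighbouring flask computed to 83.7% and 0.166.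

(The numbers in the tables were generated by integration from invented constants; scatter was added.)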